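Everything rests on cutting the C3–C4 bond of the 5,6-dihydropyran-2-one ring. Ring atom C3 is flanked by the lactone carbonyl C2, the enolised carbonyl C4 and the exocyclic side-chain ketone. It can therefore be introduced as the nucleophilic CH2 of a β-keto ester, and C4 as a plain ester carbon. One base-induced Dieckmann condensation then closes the only ring and completes the tricarbonyl array, with C6 carried in from methyl (R)-3-hydroxybutanoate. The precursor is the open-chain β-keto ester of that hydroxy ester. It already bears the whole silyl-protected side chain, whose skipped diene comes from a ruthenium-catalysed alkene–alkyne coupling.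

Key step: step 10

Remark: the 3-acyl-4-hydroxypyranone is a mobile tricarbonyl tautomer system, and all such compounds are written as the C4 enol drawn for the target. Side-chain locants: C2 is the acid α-carbon, C1' the carbinol carbon and C2' the methyl-bearing carbon.

Step 1
Reactants: 1 (S)-2-methylbutanoic acid; 2 potassium methyl malonate
Product: 4 methyl (4S)-4-methyl-3-oxohexanoate, via acyl imidazolide 3 (not isolated)
Conditions: CDI, THF, rt; then 2, MgCl2, Et3N, MeCN, rt → 40 °C; 1 M HCl work-up
Reagents that add atoms: 1,1'-carbonyldiimidazole, O=C(n1ccnc1)n1ccnc1 (imidazolyl group of 3 only)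
Why: Masamune–Brooks homologation, in which the acyl imidazolide C-acylates the magnesium enolate of the malonate half-ester and loss of CO2 gives the β-keto ester, without any strong base that could racemise the stereocentre of 1 (the future C2').

Step 2
Reactants: 4 methyl (4S)-4-methyl-3-oxohexanoate
Product: 5 methyl (3S,4S)-3-hydroxy-4-methylhexanoate
Conditions: RuCl2[(R)-BINAP] (0.5 mol %), H2 (50 atm), MeOH, 50 °C
Reagents that add atoms: none
Why: Noyori asymmetric hydrogenation, in which chelation of ketone and ester to the divalent ruthenium hydride lets the (R)-BINAP ligand fix the face of hydride delivery, giving the alcohol in the same spatial sense as (R)-3-hydroxybutanoate (descriptor 3S only because sec-butyl outranks CH2CO2Me) and leaving C4 untouched.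

Step 3
Reactants: 5 methyl (3S,4S)-3-hydroxy-4-methylhexanoate
Product: 6 2-(trimethylsilyl)ethyl (3S,4S)-3-hydroxy-4-methylhexanoate
Conditions: Me3SiCH2CH2OH (5 equiv), Ti(OiPr)4 (0.2 equiv), toluene, 100 °C, MeOH distilled off
Reagents that add atoms: 2-(trimethylsilyl)ethanol, C[Si](C)(C)CCO
Why: Titanate-mediated transesterification is essentially neutral, tolerates a free β-hydroxy group and is driven by removal of methanol, and it is placed here so that the fluoride-labile ester is installed while the α-carbon is still unbranched.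

Step 4
Reactants: 6 2-(trimethylsilyl)ethyl (3S,4S)-3-hydroxy-4-methylhexanoate; 7 allyl bromide
Product: 8 2-(trimethylsilyl)ethyl (2R,3R,4S)-3-hydroxy-4-methyl-2-(prop-2-enyl)hexanoate
Conditions: LiN(iPr)2 (2.2 equiv), THF, −78 → −20 °C; 7, DMPU, −78 → −20 °C; cold 1 M HCl
Reagents that add atoms: none
Why: Fráter–Seebach alkylation, in which the dilithio alkoxide–enolate forms a rigid six-membered chelate and allyl bromide approaches the face away from the sec-butyl group on C3, setting C2 as R, anti to the C3 oxygen.

Step 5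
Reactants: 8 2-(trimethylsilyl)ethyl (2R,3R,4S)-3-hydroxy-4-methyl-2-(prop-2-enyl)hexanoate
Product: 9 2-(trimethylsilyl)ethyl (2R,3R,4S)-3-(tert-butyldimethylsilyloxy)-4-methyl-2-(prop-2-enyl)hexanoate
Conditions: TBSOTf, 2,6-lutidine, CH2Cl2, 0 °C → rt
Reagents that add atoms: tert-butyldimethylsilyl trifluoromethanesulfonate, CC(C)(C)[Si](C)(C)OS(=O)(=O)C(F)(F)F
Why: Silyl triflate silylation with a non-nucleophilic base is the standard protection of a hindered secondary alcohol, and the bulky ether later blocks O-acylation and retro-aldol cleavage and shields the neighbouring α-hydrogen.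

Step 6
Reactants: 9 2-(trimethylsilyl)ethyl (2R,3R,4S)-3-(tert-butyldimethylsilyloxy)-4-methyl-2-(prop-2-enyl)hexanoate; 10 methyl pent-4-ynoate
Product: 11 9-methyl 1-[2-(trimethylsilyl)ethyl] (2R,3E)-2-[(1R,2S)-1-(tert-butyldimethylsilyloxy)-2-methylbutyl]-6-methylidenenon-3-enedioate
Conditions: [CpRu(MeCN)3]PF6 (10 mol %), acetone, rt
Reagents that add atoms: none
Why: Ruthenium-catalysed Alder-ene-type alkene–alkyne coupling, in which oxidative cyclisation on the CpRu cation joins the alkene terminus to the internal alkyne carbon, and β-hydride elimination of an allylic CH2 hydrogen followed by reductive elimination gives the branched 1,4-diene with the new E alkene under neutral conditions that leave C2 and both silyl groups alone.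

Step 7
Reactants: 11 9-methyl 1-[2-(trimethylsilyl)ethyl] (2R,3E)-2-[(1R,2S)-1-(tert-butyldimethylsilyloxy)-2-methylbutyl]-6-methylidenenon-3-enedioate
Product: 13 (6E,8R)-8-[(1R,2S)-1-(tert-butyldimethylsilyloxy)-2-methylbutyl]-4-methylidene-9-oxo-9-[2-(trimethylsilyl)ethoxy]non-6-enoic acid, via trimethylstannyl ester 12 (not isolated)
Conditions: Me3SnOH (4 equiv), ClCH2CH2Cl, 65 °C; 0.5 M HCl wash
Reagents that add atoms: trimethyltin hydroxide, C[Sn](C)(C)O
Why: Trimethyltin hydroxide ester cleavage is a near-neutral hydrolysis that discriminates by steric access, so the unhindered methyl ester should react while the α-branched ester next to the silyl ether stays, and the base-sensitive allylic α-stereocentre C2 is neither epimerised nor conjugated.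

Step 8
Reactants: 13 chain acid; 14 Meldrum's acid
Product: 15 2-(trimethylsilyl)ethyl (2R,3E)-2-[(1R,2S)-1-(tert-butyldimethylsilyloxy)-2-methylbutyl]-9-(2,2-dimethyl-4,6-dioxo-1,3-dioxan-5-ylidene)-9-hydroxy-6-methylidenenon-3-enoate
Conditions: DCC, DMAP (1.5 equiv), CH2Cl2, 0 °C → rt; cold aq KHSO4 wash
Reagents that add atoms: none
Why: Carbodiimide/DMAP C-acylation of Meldrum's acid, in which the acylpyridinium ion from the unhindered acid is captured at carbon by the very acidic dioxanedione under weakly basic conditions that do not disturb C2, the diene or the silyl groups.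

Step 9
Reactants: 15 acyl Meldrum's acid; 16 methyl (R)-3-hydroxybutanoate
Product: 18 1-[2-(trimethylsilyl)ethyl] 11-[(2R)-4-methoxy-4-oxobutan-2-yl] (2R,3E)-2-[(1R,2S)-1-(tert-butyldimethylsilyloxy)-2-methylbutyl]-6-methylidene-9-oxoundec-3-enedioate, via acylketene 17 (not isolated)
Conditions: 16 (1.5 equiv), toluene, 100 °C
Reagents that add atoms: none
Why: Thermal cycloreversion of the acyl Meldrum's acid expels acetone and CO2, and the acylketene is trapped at the oxygen of the secondary alcohol (acylketene alcoholysis) under neutral conditions, so the C–O bond of 16 is never broken and its R configuration is kept.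

Step 10
Reactants: 18 β-keto ester of methyl (R)-3-hydroxybutanoate carrying the protected chain
Product: 19 2-(trimethylsilyl)ethyl (2R,3E)-2-[(1R,2S)-1-(tert-butyldimethylsilyloxy)-2-methylbutyl]-9-[(6R)-4-hydroxy-6-methyl-2-oxo-5,6-dihydro-2H-pyran-3-yl]-6-methylidene-9-oxonon-3-enoate
Conditions: KOtBu (1.0 equiv, added slowly), THF, 0 °C → rt; cold 0.5 M HCl
Reagents that add atoms: none
Why: The alkoxide takes a proton from the CH2 held between the chain ketone and the acyloxy carbonyl, the potassium enolate carbon adds to the methyl ester carbonyl, and collapse of the tetrahedral intermediate expels methoxide and leaves the new ring C3–C4 bond. This is a Dieckmann condensation of the Lacey–Dieckmann type, the established way from β-keto esters of 3-hydroxy esters to 3-acyl-4-hydroxy-5,6-dihydropyran-2-ones. The single ring closes in the 6-exo-trig mode through a six-membered transition state in which the C6 methyl group can sit equatorial. No stereocentre is created, because C6 arrives unchanged from 16 and C2, C1' and C2' are spectators. The selectivity needed is enolisation at the 1,3-dicarbonyl CH2 only, since an enolate at CH2CO2Me would expel the acyloxy group (E1cB) and one at the allylic, doubly activated C2 would epimerise it or move the alkene into conjugation. This selectivity is secured by the large acidity gap, by never having base in excess, and by the OTBS and sec-butyl groups that crowd the C2 hydrogen, while the released methoxide is consumed at once by the far more acidic tricarbonyl product, making the closure irreversible.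

Step 11
Reactants: 19 protected target (silylethyl ester and TBS ether)
Product: 20 (2R,3E)-2-[(1R,2S)-1-(tert-butyldimethylsilyloxy)-2-methylbutyl]-9-[(6R)-4-hydroxy-6-methyl-2-oxo-5,6-dihydro-2H-pyran-3-yl]-6-methylidene-9-oxonon-3-enoic acid
Conditions: Bu4NF (3 equiv), THF, 0 °C → rt; 0.5 M HCl to pH 3
Reagents that add atoms: none
Why: Fluoride-induced β-fragmentation of the 2-(trimethylsilyl)ethyl ester gives ethene, Me3SiF and the carboxylate, and running it first, while the hindered TBS ether still masks the alcohol, excludes retro-aldol cleavage, with the carboxylate and the pyranone enolate being anionic forms that protect C2 and the ring from the basic medium.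

Step 12
Reactants: 20 TBS-protected acid
Product: 21 target, (2R,3E)-2-[(1R,2S)-1-hydroxy-2-methylbutyl]-9-[(6R)-4-hydroxy-6-methyl-2-oxo-5,6-dihydro-2H-pyran-3-yl]-6-methylidene-9-oxonon-3-enoic acid
Conditions: 48% aq HF, MeCN, 0 °C → rt
Reagents that add atoms: none
Why: Acidic fluoride desilylation cleaves even crowded secondary TBS ethers without any base, so the β-hydroxy acid, the skipped diene and the acylpyranone are not exposed to retro-aldol cleavage, epimerisation or alkene migration.

Compound list
1 | (S)-2-methylbutanoic acid | CC[C@H](C)C(=O)O | starting material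
2 | potassium methyl malonate (potassium 3-methoxy-3-oxopropanoate) | COC(=O)CC(=O)[O-].[K+] | starting material
3 | (2S)-1-(imidazol-1-yl)-2-methylbutan-1-one | CC[C@H](C)C(=O)n1ccnc1 | intermediate
4 | methyl (4S)-4-methyl-3-oxohexanoate | COC(=O)CC(=O)[C@@H](C)CC | intermediate
5 | methyl (3S,4S)-3-hydroxy-4-methylhexanoate | COC(=O)C[C@H](O)[C@@H](C)CC | intermediate
6 | 2-(trimethylsilyl)ethyl (3S,4S)-3-hydroxy-4-methylhexanoate | C[Si](C)(C)CCOC(=O)C[C@H](O)[C@@H](C)CC | intermediate
7 | allyl bromide | C=CCBr | starting material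
8 | 2-(trimethylsilyl)ethyl (2R,3R,4S)-3-hydroxy-4-methyl-2-(prop-2-enyl)hexanoate | C=CC[C@@H](C(=O)OCC[Si](C)(C)C)[C@H](O)[C@@H](C)CC | intermediate
9 | 2-(trimethylsilyl)ethyl (2R,3R,4S)-3-(tert-butyldimethylsilyloxy)-4-methyl-2-(prop-2-enyl)hexanoate | C=CC[C@@H](C(=O)OCC[Si](C)(C)C)[C@H](O[Si](C)(C)C(C)(C)C)[C@@H](C)CC | intermediate
10 | methyl pent-4-ynoate | C#CCCC(=O)OC | starting material
11 | 9-methyl 1-[2-(trimethylsilyl)ethyl] (2R,3E)-2-[(1R,2S)-1-(tert-butyldimethylsilyloxy)-2-methylbutyl]-6-methylidenenon-3-enedioate | C=C(C/C=C/[C@@H](C(=O)OCC[Si](C)(C)C)[C@H](O[Si](C)(C)C(C)(C)C)[C@@H](C)CC)CCC(=O)OC | intermediate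
12 | 9-trimethylstannyl ester corresponding to 11 | C=C(C/C=C/[C@@H](C(=O)OCC[Si](C)(C)C)[C@H](O[Si](C)(C)C(C)(C)C)[C@@H](C)CC)CCC(=O)O[Sn](C)(C)C | intermediate
13 | (6E,8R)-8-[(1R,2S)-1-(tert-butyldimethylsilyloxy)-2-methylbutyl]-4-methylidene-9-oxo-9-[2-(trimethylsilyl)ethoxy]non-6-enoic acid | C=C(C/C=C/[C@@H](C(=O)OCC[Si](C)(C)C)[C@H](O[Si](C)(C)C(C)(C)C)[C@@H](C)CC)CCC(=O)O | intermediate
14 | Meldrum's acid (2,2-dimethyl-1,3-dioxane-4,6-dione) | CC1(C)OC(=O)CC(=O)O1 | starting material
15 | acyl Meldrum's acid of 13, enol form | C=C(C/C=C/[C@@H](C(=O)OCC[Si](C)(C)C)[C@H](O[Si](C)(C)C(C)(C)C)[C@@H](C)CC)CCC(O)=C1C(=O)OC(C)(C)OC1=O | intermediate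
16 | methyl (R)-3-hydroxybutanoate | C[C@@H](O)CC(=O)OC | starting material
17 | acylketene from 15 | C=C(C/C=C/[C@@H](C(=O)OCC[Si](C)(C)C)[C@H](O[Si](C)(C)C(C)(C)C)[C@@H](C)CC)CCC(=O)C=C=O | intermediate
18 | 1-[2-(trimethylsilyl)ethyl] 11-[(2R)-4-methoxy-4-oxobutan-2-yl] (2R,3E)-2-[(1R,2S)-1-(tert-butyldimethylsilyloxy)-2-methylbutyl]-6-methylidene-9-oxoundec-3-enedioate | C=C(C/C=C/[C@@H](C(=O)OCC[Si](C)(C)C)[C@H](O[Si](C)(C)C(C)(C)C)[C@@H](C)CC)CCC(=O)CC(=O)O[C@H](C)CC(=O)OC | intermediate
19 | protected target (2-(trimethylsilyl)ethyl ester, TBS ether) | C=C(C/C=C/[C@@H](C(=O)OCC[Si](C)(C)C)[C@H](O[Si](C)(C)C(C)(C)C)[C@@H](C)CC)CCC(=O)C1=C(O)C[C@@H](C)OC1=O | intermediate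
20 | TBS ether of the target acid | C=C(C/C=C/[C@@H](C(=O)O)[C@H](O[Si](C)(C)C(C)(C)C)[C@@H](C)CC)CCC(=O)C1=C(O)C[C@@H](C)OC1=O | intermediate
21 | (2R,3E)-2-[(1R,2S)-1-hydroxy-2-methylbutyl]-9-[(6R)-4-hydroxy-6-methyl-2-oxo-5,6-dihydro-2H-pyran-3-yl]-6-methylidene-9-oxonon-3-enoic acid | C=C(C/C=C/[C@@H](C(=O)O)[C@H](O)[C@@H](C)CC)CCC(=O)C1=C(O)C[C@@H](C)OC1=O | target

Total step count: 12. Longest linear sequence: 12 steps (1 → 21). All other building blocks (2, 7, 10, 14, 16) are purchased.

Steps most likely to fail

Step 10. Ring closure may be slower than proton shuffling. In that case β-elimination of the acyloxy group from the hydroxybutanoate part, or epimerisation and alkene migration at C2, would consume material.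
- The fallback builds the ring first and attaches the chain afterwards. It sets out from 16 and 13 and comes back at 19.
- Compound 16 undergoes a crossed Claisen condensation with excess lithium enolate of tert-butyl acetate (LiN(iPr)2, THF, −78 → −20 °C) to give tert-butyl (5R)-5-hydroxy-3-oxohexanoate F1.
- CF3CO2H in CH2Cl2 lactonises this to (6R)-4-hydroxy-6-methyl-5,6-dihydro-2H-pyran-2-one F2.
- Acid 13 is esterified with F2 (DCC, catalytic DMAP, CH2Cl2) to the 4-O-acyl enol ester F3.
- Stoichiometric DMAP in the same flask induces the Fries-type O-to-C acyl shift to 19.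

Step 6. Regiocontrol between branched and linear coupling in the ruthenacycle may be poor, or turnover with the crowded alkene may be sluggish.
- The fallback replaces the ene coupling by an allyl–vinyl cross-coupling. It sets out from 9 and 10 and comes back at 11.
- Linear-selective palladium-catalysed allylic C–H acetoxylation of 9 (Pd(OAc)2, benzoquinone, DMSO/AcOH, 40 °C) shifts the alkene. The product is 2-(trimethylsilyl)ethyl (2R,3E)-5-acetoxy-2-[(1R,2S)-1-(tert-butyldimethylsilyloxy)-2-methylbutyl]pent-3-enoate F4.
- Stannylcupration of 10 (Me3SnCu·SMe2, MeOH, THF, −63 °C) gives methyl 4-(trimethylstannyl)pent-4-enoate F5.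
- Stille coupling of F4 with F5 (Pd2(dba)3, LiCl, DMF, rt → 50 °C) at the unhindered allyl terminus gives 11.

Step 7. Discrimination between the two esters may be incomplete, or the alkene may migrate into conjugation during the prolonged warm hydrolysis.
- The fallback removes the hydrolysis from the advanced chain by building the β-keto ester on the alkyne before the coupling. It sets out from 10 (with 14, 16 and 9) and comes back at 18.
- Compound 10 is saponified (LiOH, THF/H2O) to pent-4-ynoic acid F6.
- DCC/DMAP acylation of 14 with F6 gives 5-(1-hydroxypent-4-ynylidene)-2,2-dimethyl-1,3-dioxane-4,6-dione F7.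
- Heating F7 with 16 in toluene passes through the alkynyl acylketene F8 and gives (2R)-4-methoxy-4-oxobutan-2-yl 3-oxohept-6-ynoate F9.
- F9 is coupled with 9 under the conditions of step 6 to give 18 directly.

Further compounds
F1 | step 10 | tert-butyl (5R)-5-hydroxy-3-oxohexanoate | C[C@@H](O)CC(=O)CC(=O)OC(C)(C)C
F2 | step 10 | (6R)-4-hydroxy-6-methyl-5,6-dihydro-2H-pyran-2-one | C[C@@H]1CC(O)=CC(=O)O1
F3 | step 10 | (6R)-6-methyl-2-oxo-5,6-dihydro-2H-pyran-4-yl ester of acid 13 | C=C(C/C=C/[C@@H](C(=O)OCC[Si](C)(C)C)[C@H](O[Si](C)(C)C(C)(C)C)[C@@H](C)CC)CCC(=O)OC1=CC(=O)O[C@H](C)C1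
F4 | step 6 | 2-(trimethylsilyl)ethyl (2R,3E)-5-acetoxy-2-[(1R,2S)-1-(tert-butyldimethylsilyloxy)-2-methylbutyl]pent-3-enoate | CC(=O)OC/C=C/[C@@H](C(=O)OCC[Si](C)(C)C)[C@H](O[Si](C)(C)C(C)(C)C)[C@@H](C)CC
F5 | step 6 | methyl 4-(trimethylstannyl)pent-4-enoate | C=C(CCC(=O)OC)[Sn](C)(C)C
F6 | step 7 | pent-4-ynoic acid | C#CCCC(=O)O
F7 | step 7 | 5-(1-hydroxypent-4-ynylidene)-2,2-dimethyl-1,3-dioxane-4,6-dione | C#CCCC(O)=C1C(=O)OC(C)(C)OC1=O
F8 | step 7 | hept-1-en-6-yne-1,3-dione (alkynyl acylketene) | C#CCCC(=O)C=C=O
F9 | step 7 | (2R)-4-methoxy-4-oxobutan-2-yl 3-oxohept-6-ynoate | C#CCCC(=O)CC(=O)O[C@H](C)CC(=O)OC
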